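**Plan**
- Retrosynthetic cuts: the aryl O–CH2 ether bond (Mitsunobu), the side-chain CH2–C(Me)= bond (Negishi), then ring A at C2–C3 (radical cyclisation), at C3–C4 (acetate enolate acylation), at the two C5–CH3 bonds and at C6–C1 (conjugate addition to 5,6-dihydro-2H-pyran-2-one).
- Enabling feature: in ring A (C1 bearing =CH2, C2, C3, C4 carbinol, C5 CMe2, C6 bearing the chain) the C4 oxygen can be a ketone whose only enolisable neighbour is C3, because C5 is quaternary. C3 stands 1,3 to the methylene-bearing C1, so a C3 radical of a chloro keto ester can close onto the CH2 of an isopropenyl group held at C6.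
- Forward order: lactone 5 supplies C4, C5, C6, C1 and the two-carbon arm; chain extension and chlorination give the open-chain precursor 11; ring A closes in step 6; the side chain is then joined through an alkylzinc reagent and the coumarin is attached last.
- Stereochemistry: C6 from the Rh/(R)-BINAP 1,4-addition; C4 from hydride attack anti to the C6 chain (equatorial alcohol, cis to the chain); the E-alkene from a stereodefined enol triflate coupled with retention.

Key step: step 6

Assumption: the enantioface selection of the Rh/(R)-BINAP catalyst on 5,6-dihydro-2H-pyran-2-one is taken to be the same as on cyclohex-2-enone, which places the isopropenyl group as in (R)-3. TBDPS = tert-butyldiphenylsilyl.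

**Step 1**
Reactants: 1 5,6-dihydro-2H-pyran-2-one; 2 potassium trifluoro(prop-1-en-2-yl)borate
Product: 3 (R)-4-(prop-1-en-2-yl)oxan-2-one
Conditions: [Rh(cod)2]BF4 (3 mol %), (R)-BINAP (3.3 mol %), Et3N, toluene/H2O, 90 °C
Reagents that add atoms: none
Why: Rhodium-catalysed asymmetric 1,4-addition of an alkenylboron reagent to a cyclic enoate (Hayashi–Miyaura reaction); the BINAP-bound alkenylrhodium species should add to one enantioface of the lactone and so set the later C6 of ring A.

**Step 2**
Reactants: 3 (R)-4-(prop-1-en-2-yl)oxan-2-one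
Product: 5 (S)-3,3-dimethyl-4-(prop-1-en-2-yl)oxan-2-one, via monomethyl lactone 4 (not isolated)
Conditions: LiN(iPr)2 (1.1 equiv), THF, −78 °C, MeI; then LiN(iPr)2 (1.3 equiv), −78 °C, MeI, to 0 °C
Reagents that add atoms: iodomethane, CI
Why: Two successive lactone enolate alkylations build the quaternary C5; the stereocentre is not enolisable and stays untouched, its descriptor changing from R to S only through the CIP priorities.

**Step 3**
Reactants: 5 (S)-3,3-dimethyl-4-(prop-1-en-2-yl)oxan-2-one
Product: 8 (S)-3-[2-(tert-butyldiphenylsilyloxy)ethyl]-2,2,4-trimethylpent-4-enoic acid, via potassium hydroxy carboxylate 6 (not isolated), via bis-silylated acid 7 (not isolated)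
Conditions: KOH (1.05 equiv), MeOH/H2O, 50 °C; evaporate; TBDPSCl, imidazole, DMF, rt; then K2CO3, MeOH/THF/H2O, rt; pH 5 work-up
Reagents that add atoms: potassium hydroxide, [K+].[OH-]; tert-butyl(chloro)diphenylsilane, CC(C)(C)[Si](Cl)(c1ccccc1)c1ccccc1
Why: Saponification, exhaustive silylation of the hydroxy carboxylate and selective solvolysis of the labile silyl ester is the standard way to open a lactone to a silyloxy acid without relactonisation.

**Step 4**
Reactants: 8 (S)-3-[2-(tert-butyldiphenylsilyloxy)ethyl]-2,2,4-trimethylpent-4-enoic acid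
Product: 10 ethyl (S)-5-[2-(tert-butyldiphenylsilyloxy)ethyl]-4,4,6-trimethyl-3-oxohept-6-enoate, via acid chloride 9 (not isolated)
Conditions: Me2C=C(Cl)NMe2, CH2Cl2, 0 °C to rt; then LiCH2CO2Et (3 equiv, from EtOAc and LiN(iPr)2), THF, −78 °C
Reagents that add atoms: ethyl acetate, CCOC(C)=O
Why: Acid chloride formation under neutral conditions with the α-chloro enamine, then crossed Claisen acylation of the lithium enolate of ethyl acetate, which is reliable with pivaloyl-type chlorides and spares the isopropenyl group and the silyl ether.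

**Step 5**
Reactants: 10 ethyl (S)-5-[2-(tert-butyldiphenylsilyloxy)ethyl]-4,4,6-trimethyl-3-oxohept-6-enoate
Product: 11 ethyl (5S)-2-chloro-5-[2-(tert-butyldiphenylsilyloxy)ethyl]-4,4,6-trimethyl-3-oxohept-6-enoate as both C2 epimers
Conditions: NCS (1.05 equiv), Mg(ClO4)2 (10 mol %), EtOAc, rt
Reagents that add atoms: N-chlorosuccinimide, O=C1CCC(=O)N1Cl
Why: Lewis-acid-catalysed electrophilic α-chlorination of a β-keto ester through its magnesium-bound enol; NCS should leave the isolated 1,1-disubstituted alkene alone, which a more aggressive chlorine source might not.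

**Step 6**
Reactants: 11 ethyl (5S)-2-chloro-5-[2-(tert-butyldiphenylsilyloxy)ethyl]-4,4,6-trimethyl-3-oxohept-6-enoate
Product: 12 ethyl (4S)-1-chloro-4-[2-(tert-butyldiphenylsilyloxy)ethyl]-3,3-dimethyl-5-methylidene-2-oxocyclohexane-1-carboxylate as either C1 epimer
Conditions: Mn(OAc)3·2H2O (2.2 equiv), Cu(OAc)2·H2O (1 equiv), degassed AcOH, 50 °C
Reagents that add atoms: none
Why: Mn(OAc)3 forms the trivalent manganese enolate at C3, the only enolisable position because C5 is quaternary, and inner-sphere electron transfer releases an electrophilic C3 radical. This radical adds to the unsubstituted CH2 terminus of the isopropenyl group in a 6-endo-trig closure that forms the C2–C3 bond and ring A; 3-oxohept-6-enyl radicals with the ketone inside the forming ring and a 1,1-disubstituted acceptor are known to prefer this mode over 5-exo attack. The tertiary C1 radical is captured by Cu(OAc)2 as an alkylcopper species that loses a β-hydrogen from the unhindered methyl group to give the exocyclic methylene, and the divalent copper is regenerated by the second equivalent of Mn(OAc)3. The closest known reaction type is the Mn(OAc)3/Cu(OAc)2 oxidative radical cyclisation of unsaturated α-chloro β-keto esters to methylenecyclohexanes. The C6 stereocentre is carried in unchanged from 11, and the new centre at C3 (Cl, CO2Et) forms without control, which does no harm because both groups are removed in steps 7 and 8. The step needs endo over exo closure, exocyclic over endocyclic elimination and no second oxidation; the alkene substitution pattern, the accessible methyl hydrogens and the chlorine, which leaves 12 without an enolisable hydrogen, should secure these.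

**Step 7**
Reactants: 12 ethyl (4S)-1-chloro-4-[2-(tert-butyldiphenylsilyloxy)ethyl]-3,3-dimethyl-5-methylidene-2-oxocyclohexane-1-carboxylate
Product: 13 ethyl (4S)-4-[2-(tert-butyldiphenylsilyloxy)ethyl]-3,3-dimethyl-5-methylidene-2-oxocyclohexane-1-carboxylate as C1 epimers and enol
Conditions: Zn dust, AcOH, rt
Reagents that add atoms: none
Why: Reductive dehalogenation of the activated C–Cl bond by zinc gives a zinc enolate that acetic acid protonates, while the alkene, ester and silyl ether are inert.

**Step 8**
Reactants: 13 ethyl (4S)-4-[2-(tert-butyldiphenylsilyloxy)ethyl]-3,3-dimethyl-5-methylidene-2-oxocyclohexane-1-carboxylate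
Product: 14 (S)-3-[2-(tert-butyldiphenylsilyloxy)ethyl]-2,2-dimethyl-4-methylidenecyclohexan-1-one
Conditions: LiCl, DMSO, H2O, 150 °C
Reagents that add atoms: none
Why: Krapcho dealkoxycarbonylation under neutral conditions; the alkene is γ,δ to the ketone and cannot move into conjugation by enolisation.

**Step 9**
Reactants: 14 (S)-3-[2-(tert-butyldiphenylsilyloxy)ethyl]-2,2-dimethyl-4-methylidenecyclohexan-1-one
Product: 15 (S)-3-(2-hydroxyethyl)-2,2-dimethyl-4-methylidenecyclohexan-1-one
Conditions: Bu4NF, THF, rt
Reagents that add atoms: none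
Why: Fluoride-induced cleavage of the silyl ether; the ketone, with no stereocentre at its enolisable side, tolerates the mildly basic medium.

**Step 10**
Reactants: 15 (S)-3-(2-hydroxyethyl)-2,2-dimethyl-4-methylidenecyclohexan-1-one
Product: 16 (S)-3-(2-iodoethyl)-2,2-dimethyl-4-methylidenecyclohexan-1-one
Conditions: I2, PPh3, imidazole, CH2Cl2, 0 °C to rt
Reagents that add atoms: iodine, II
Why: Appel-type iodination of a primary alcohol through its alkoxyphosphonium salt, under conditions that leave the ketone and the alkene untouched.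

**Step 11**
Reactants: 17 ethyl acetoacetate
Product: 18 ethyl (2E)-3-(trifluoromethanesulfonyloxy)but-2-enoate
Conditions: aq. Me4NOH, Tf2O, hexane, 5 °C
Reagents that add atoms: trifluoromethanesulfonic anhydride, O=S(=O)(OS(=O)(=O)C(F)(F)F)C(F)(F)F
Why: O-sulfonylation of a β-keto ester enolate; with a non-chelating ammonium counter-ion the enolate should adopt the dipole-minimised geometry and give the E-triflate (triflate trans to the ester).

**Step 12**
Reactants: 16 (S)-3-(2-iodoethyl)-2,2-dimethyl-4-methylidenecyclohexan-1-one; 18 ethyl (2E)-3-(trifluoromethanesulfonyloxy)but-2-enoate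
Product: 20 ethyl (2E)-5-[(1S)-2,2-dimethyl-6-methylidene-3-oxocyclohexyl]-3-methylpent-2-enoate, via alkylzinc iodide 19 (not isolated)
Conditions: Zn dust (activated by BrCH2CH2Br and Me3SiCl), THF, 40 °C; then 18, Pd(PPh3)4 (5 mol %), THF, rt
Reagents that add atoms: none
Why: Negishi coupling of a primary alkylzinc iodide, which tolerates the hindered ketone, with an alkenyl triflate; oxidative addition to zerovalent palladium and reductive elimination proceed with retention, so the E-geometry of 18 should be carried into the trisubstituted alkene.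

**Step 13**
Reactants: 20 ethyl (2E)-5-[(1S)-2,2-dimethyl-6-methylidene-3-oxocyclohexyl]-3-methylpent-2-enoate
Product: 21 (1R,3S)-3-[(3E)-5-hydroxy-3-methylpent-3-en-1-yl]-2,2-dimethyl-4-methylidenecyclohexan-1-ol
Conditions: LiAlH4, Et2O, −78 to 0 °C
Reagents that add atoms: none
Why: Hydride reduction of the ketone and 1,2-reduction of the β,β-disubstituted enoate in one operation; the small hydride should attack the C4 carbonyl on the face anti to the C6 chain (axial attack on the chair with equatorial chain) and give the equatorial 4R alcohol cis to the chain, as with 2,2-dimethylcyclohexanones.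

**Step 14**
Reactants: 21 (1R,3S)-3-[(3E)-5-hydroxy-3-methylpent-3-en-1-yl]-2,2-dimethyl-4-methylidenecyclohexan-1-ol; 22 isofraxidin (7-hydroxy-6,8-dimethoxy-2H-chromen-2-one)
Product: 23 7-{[(2E)-5-[(1S,3R)-3-hydroxy-2,2-dimethyl-6-methylidenecyclohexyl]-3-methylpent-2-en-1-yl]oxy}-6,8-dimethoxy-2H-chromen-2-one
Conditions: PPh3, DIAD, THF, 0 °C to rt
Reagents that add atoms: none
Why: Mitsunobu etherification of the acidic coumarin phenol with the primary allylic alcohol; the neopentyl-type secondary alcohol next to the quaternary carbon should not be activated, so no protecting group is needed.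

**Compound list**
1 | 5,6-dihydro-2H-pyran-2-one | O=C1C=CCCO1 | starting material
2 | potassium trifluoro(prop-1-en-2-yl)borate | [K+].C=C(C)[B-](F)(F)F | starting material
3 | (R)-4-(prop-1-en-2-yl)oxan-2-one | O=C1OCC[C@@H](C(C)=C)C1 | intermediate
4 | (4R)-3-methyl-4-(prop-1-en-2-yl)oxan-2-one, C3 epimers, not isolated | O=C1OCC[C@@H](C(C)=C)C1C | intermediate
5 | (S)-3,3-dimethyl-4-(prop-1-en-2-yl)oxan-2-one | O=C1OCC[C@@H](C(C)=C)C1(C)C | intermediate
6 | potassium (S)-3-(2-hydroxyethyl)-2,2,4-trimethylpent-4-enoate, not isolated | [K+].[O-]C(=O)C(C)(C)[C@@H](CCO)C(C)=C | intermediate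
7 | tert-butyldiphenylsilyl (S)-3-[2-(tert-butyldiphenylsilyloxy)ethyl]-2,2,4-trimethylpent-4-enoate, not isolated | CC(C)(C)[Si](c1ccccc1)(c1ccccc1)OC(=O)C(C)(C)[C@@H](CCO[Si](c1ccccc1)(c1ccccc1)C(C)(C)C)C(C)=C | intermediate
8 | (S)-3-[2-(tert-butyldiphenylsilyloxy)ethyl]-2,2,4-trimethylpent-4-enoic acid | OC(=O)C(C)(C)[C@@H](CCO[Si](c1ccccc1)(c1ccccc1)C(C)(C)C)C(C)=C | intermediate
9 | (S)-3-[2-(tert-butyldiphenylsilyloxy)ethyl]-2,2,4-trimethylpent-4-enoyl chloride, not isolated | ClC(=O)C(C)(C)[C@@H](CCO[Si](c1ccccc1)(c1ccccc1)C(C)(C)C)C(C)=C | intermediate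
10 | ethyl (S)-5-[2-(tert-butyldiphenylsilyloxy)ethyl]-4,4,6-trimethyl-3-oxohept-6-enoate | CCOC(=O)CC(=O)C(C)(C)[C@@H](CCO[Si](c1ccccc1)(c1ccccc1)C(C)(C)C)C(C)=C | intermediate
11 | ethyl (5S)-2-chloro-5-[2-(tert-butyldiphenylsilyloxy)ethyl]-4,4,6-trimethyl-3-oxohept-6-enoate, both C2 epimers | CCOC(=O)C(Cl)C(=O)C(C)(C)[C@@H](CCO[Si](c1ccccc1)(c1ccccc1)C(C)(C)C)C(C)=C | intermediate
12 | ethyl (4S)-1-chloro-4-[2-(tert-butyldiphenylsilyloxy)ethyl]-3,3-dimethyl-5-methylidene-2-oxocyclohexane-1-carboxylate, either C1 epimer | C=C1CC(Cl)(C(=O)OCC)C(=O)C(C)(C)[C@H]1CCO[Si](c1ccccc1)(c1ccccc1)C(C)(C)C | intermediate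
13 | ethyl (4S)-4-[2-(tert-butyldiphenylsilyloxy)ethyl]-3,3-dimethyl-5-methylidene-2-oxocyclohexane-1-carboxylate, C1 epimers | C=C1CC(C(=O)OCC)C(=O)C(C)(C)[C@H]1CCO[Si](c1ccccc1)(c1ccccc1)C(C)(C)C | intermediate
14 | (S)-3-[2-(tert-butyldiphenylsilyloxy)ethyl]-2,2-dimethyl-4-methylidenecyclohexan-1-one | C=C1CCC(=O)C(C)(C)[C@H]1CCO[Si](c1ccccc1)(c1ccccc1)C(C)(C)C | intermediate
15 | (S)-3-(2-hydroxyethyl)-2,2-dimethyl-4-methylidenecyclohexan-1-one | C=C1CCC(=O)C(C)(C)[C@H]1CCO | intermediate
16 | (S)-3-(2-iodoethyl)-2,2-dimethyl-4-methylidenecyclohexan-1-one | C=C1CCC(=O)C(C)(C)[C@H]1CCI | intermediate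
17 | ethyl acetoacetate | CCOC(=O)CC(C)=O | starting material
18 | ethyl (2E)-3-(trifluoromethanesulfonyloxy)but-2-enoate | CCOC(=O)/C=C(\C)OS(=O)(=O)C(F)(F)F | intermediate
19 | {2-[(1S)-2,2-dimethyl-6-methylidene-3-oxocyclohexyl]ethyl}(iodo)zinc, not isolated | C=C1CCC(=O)C(C)(C)[C@H]1CC[Zn]I | intermediate
20 | ethyl (2E)-5-[(1S)-2,2-dimethyl-6-methylidene-3-oxocyclohexyl]-3-methylpent-2-enoate | C=C1CCC(=O)C(C)(C)[C@H]1CC/C(C)=C/C(=O)OCC | intermediate
21 | (1R,3S)-3-[(3E)-5-hydroxy-3-methylpent-3-en-1-yl]-2,2-dimethyl-4-methylidenecyclohexan-1-ol | C=C1CC[C@@H](O)C(C)(C)[C@H]1CC/C(C)=C/CO | intermediate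
22 | isofraxidin (7-hydroxy-6,8-dimethoxy-2H-chromen-2-one) | COc1cc2ccc(=O)oc2c(OC)c1O | starting material
23 | 7-{[(2E)-5-[(1S,3R)-3-hydroxy-2,2-dimethyl-6-methylidenecyclohexyl]-3-methylpent-2-en-1-yl]oxy}-6,8-dimethoxy-2H-chromen-2-one | C=C1CC[C@@H](O)C(C)(C)[C@H]1CC/C(C)=C/COc1c(OC)cc2ccc(=O)oc2c1OC | target

**Count**
Total steps: 14. Longest linear sequence: 13 steps (steps 1 to 10, then 12 to 14); step 11 makes the coupling partner.

**Steps most likely to fail**

Step 6. The radical may close at the substituted alkene carbon, the copper intermediate may lose a ring hydrogen instead of a methyl hydrogen, or the C1 centre may be captured ionically by acetate or by the ether oxygen. The fallback makes the same C2–C3 bond by polar allylic alkylation, and sets out from 8. Ene-type chlorination of the isopropenyl group (NaOCl, CeCl3·7H2O, CH2Cl2/H2O, 0 °C) should give (R)-4-(chloromethyl)-3-[2-(tert-butyldiphenylsilyloxy)ethyl]-2,2-dimethylpent-4-enoic acid F1. Treatment with Me2C=C(Cl)NMe2 should give (S)-4-(chloromethyl)-3-[2-(tert-butyldiphenylsilyloxy)ethyl]-2,2-dimethylpent-4-enoyl chloride F2, and acylation of LiCH2CO2Et at −78 °C as in step 4 should give ethyl (5R)-6-(chloromethyl)-5-[2-(tert-butyldiphenylsilyloxy)ethyl]-4,4-dimethyl-3-oxohept-6-enoate F3. A Tsuji–Trost cyclisation (Pd(PPh3)4, K2CO3, THF) then closes ring A; both termini of the 2-substituted allyl unit lead to the same skeleton, so the exocyclic methylene is fixed by construction. The sequence comes back to the route at 13 and bypasses steps 5 to 7.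

Step 1. Transfer of the α-branched alkenyl group may be slow against protodeboronation, or the enantioface discrimination may be insufficient. The fallback is a resolution and sets out from 1. Conjugate addition of isopropenylmagnesium bromide (CuI cat., Me3SiCl, THF, −78 °C) should give racemic 4-(prop-1-en-2-yl)oxan-2-one F4. Aminolysis with (R)-1-phenylethylamine and AlMe3 gives two diastereomeric hydroxy amides: (3R)-5-hydroxy-N-[(1R)-1-phenylethyl]-3-(prop-1-en-2-yl)pentanamide F5 is separated by crystallisation or chromatography from (3S)-5-hydroxy-N-[(1R)-1-phenylethyl]-3-(prop-1-en-2-yl)pentanamide F6. Relactonisation of F5 in dilute aqueous HCl/THF releases the amine and comes back to the route at 3.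

Step 13. Hydride delivery to the C4 carbonyl may show poor facial selectivity, or hydride may add in conjugate fashion to the enoate. The fallback separates the two reductions and puts the ketone under reagent control, setting out from 20. (S)-2-Methyl-CBS-oxazaborolidine with catecholborane (toluene, −78 °C) should give ethyl (2E)-5-[(1S,3R)-3-hydroxy-2,2-dimethyl-6-methylidenecyclohexyl]-3-methylpent-2-enoate F7; the sense follows that established for tert-alkyl methyl ketones, with the quaternary C5 as the large group. Reduction of the ester with iBu2AlH (CH2Cl2, −78 °C) comes back to the route at 21.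

**Further compounds**
F1 | step 6 | (R)-4-(chloromethyl)-3-[2-(tert-butyldiphenylsilyloxy)ethyl]-2,2-dimethylpent-4-enoic acid | OC(=O)C(C)(C)[C@@H](CCO[Si](c1ccccc1)(c1ccccc1)C(C)(C)C)C(CCl)=C
F2 | step 6 | (S)-4-(chloromethyl)-3-[2-(tert-butyldiphenylsilyloxy)ethyl]-2,2-dimethylpent-4-enoyl chloride | ClC(=O)C(C)(C)[C@@H](CCO[Si](c1ccccc1)(c1ccccc1)C(C)(C)C)C(CCl)=C
F3 | step 6 | ethyl (5R)-6-(chloromethyl)-5-[2-(tert-butyldiphenylsilyloxy)ethyl]-4,4-dimethyl-3-oxohept-6-enoate | CCOC(=O)CC(=O)C(C)(C)[C@@H](CCO[Si](c1ccccc1)(c1ccccc1)C(C)(C)C)C(CCl)=C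
F4 | step 1 | racemic 4-(prop-1-en-2-yl)oxan-2-one | O=C1CC(C(C)=C)CCO1
F5 | step 1 | (3R)-5-hydroxy-N-[(1R)-1-phenylethyl]-3-(prop-1-en-2-yl)pentanamide | O=C(N[C@H](C)c1ccccc1)C[C@@H](CCO)C(C)=C
F6 | step 1 | (3S)-5-hydroxy-N-[(1R)-1-phenylethyl]-3-(prop-1-en-2-yl)pentanamide | O=C(N[C@H](C)c1ccccc1)C[C@H](CCO)C(C)=C
F7 | step 13 | ethyl (2E)-5-[(1S,3R)-3-hydroxy-2,2-dimethyl-6-methylidenecyclohexyl]-3-methylpent-2-enoate | C=C1CC[C@@H](O)C(C)(C)[C@H]1CC/C(C)=C/C(=O)OCC
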